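One substrate half-life is the unit of time for this flask, and every asked time is read as a count of that unit.

| flask | substrate | first nucleophile | second nucleophile | protic impurity | remark | time |
|---|---|---|---|---|---|---|
| gamma | 0.80 M | 0.80 M | 0.88 M | 0.11 M | run made earlier |  |
| zeta | 0.80 M | 0.80 M | 0.88 M | 0.24 M | run made earlier |  |
| flask | 0.80 M | 0.800 M | 0.880 M | 0.160 M |  | 4.0 d |

| run | time / d | target / % | other capture product / % |
|---|---|---|---|
| gamma | 0.250 | 47.5 | 36.9 |
| gamma | 0.833 | 60.2 | 37.1 |
| gamma | 1.67 | 61.6 | 39.8 |
| gamma | 2.50 | 60.9 | 38.2 |
| gamma | 3.00 | 59.9 | 38.3 |
| zeta | 0.250 | 45.8 | 37.9 |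
| zeta | 0.500 | 58.8 | 40.5 |
| zeta | 0.833 | 59.9 | 39.6 |
| zeta | 1.67 | 61.3 | 38.7 |
| zeta | 3.00 | 61.4 | 39.3 |

(each reading ± 1 percentage point)

1. ratio of target to other capture product at 6.0 min
2. ratio of target to other capture product at 3.0 h
3. ratio of target to other capture product at 4.0 d

The given numbers differ in weight. The charge c(protic impurity) changes the late ratio little: from gamma at 0.11 M to zeta at 0.24 M, the last ratio of target to other capture product reads 1.56 and 1.56, and the flask's 0.160 M lies between them. The late time matters little too: gamma's target reads 61.6% at 1.67 d and 59.9% at 3.00 d, with a scatter of 1 percentage point. The early ratios are the open question, because 3.0 h and 6.0 min fall before the first reading at 0.250 d.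

So the number needed is the unit itself. At that first reading, gamma and zeta on average leave 15.9% of the charge in neither product. Counting all of that as substrate, this gives 0.0944 d as a reading of the substrate half-life, the time in which a first-order loss lowers the amount by a factor of 2.

The asked times then count 0.0441, 1.32 and 42.4 units. The last count lies past the last readings, and the late readings stand level within their scatter, so this reckoning commits to their ratio, 1.56. The first readings, at count 2.65, give ratios of 1.29 and 1.21, lower than that late ratio. The ratio therefore climbs with the count, and both early ratios should lie under these readings.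

The forecast gives 0.8, 1 and 1.57, holding that “The impurity hardly matters”.

The flask gives 0.322, 0.757 and 1.58; the two early ratios stand under the first readings.

    first nucleophile + protic impurity → quenched reagent (k = 0.0710 /M/h)
    substrate → intermediate (k = 0.350 /h)
    second nucleophile + intermediate → other capture product (k = 12.0 /M/h)
    first nucleophile + intermediate → target (k = 4.10 /M/h)
    intermediate → side product (k = 0.00810 /h)
    second nucleophile → decomposed reagent (k = 0.510 /h)

The second nucleophile's half-life by decomposition, 0.057 d, is shorter than the substrate unit, so one unit holds 1.66 of its half-lives. At 0.400 d the flask holds 0.0566% of that nucleophile's charge and 38.6% other capture product, while target draws level at count 1.96.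

With 2.0 M substrate, a first-order loss with the same unit keeps the count at 42.4, so hardly any substrate should remain at 4.0 d. The computed neighbour holds 0% substrate, yet 16.5% intermediate stands there, and the ratio is 1.48.

The runs stem from a simulated flask with constants of no real substance; the scatter is artificial.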